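**Plan**
- Retrosynthesis: the 3'-O–Si bond is cut first, then ring B at C1'–C6' and C4'–C5' (retro-[4+2], with two sulfinic acids put back), then the enol O–Si bond and the C1'=C2' alkene, and finally ring C at C2 and the formyl carbon, back to an ortho-hydroxyacetophenone that already contains ring A.
- Enabling feature: ring B is substituted only at the contiguous atoms C1' (chromon-3-yl), C2' (OMe) and C3' (OH), while C4', C5' and C6' are CH. C1'–C4' are thus a 1-(chromon-3-yl)-2-methoxy-3-silyloxybuta-1,3-diene whose two oxygens are already differentiated, and C5'–C6' an acetylene equivalent.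
- Forward order: ring A is bought, ring C is closed by a Vilsmeier–Haack reaction, the four-carbon chain is joined by Horner–Wadsworth–Emmons olefination and silylated, ring B is built last by cycloaddition and double sulfinate loss, and fluoride frees the phenol.
- Stereochemistry: the target is achiral. The only stereochemical element is the Z geometry of the trisubstituted enol ether alkene (chromonyl trans to the rest of the diene), set thermodynamically in the olefination; the sp3 centres of the cycloadduct vanish on aromatisation.

Key step: step 5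

Assumption: the acetophenone, the diazophosphonate (Ohira–Bestmann reagent) and the bis-sulfone are taken as catalogue chemicals; chiral intermediates are racemic, which is immaterial because none of their stereocentres survives.

**Route**

Step 1
Reactants: 1 2'-hydroxy-4',5',6'-trimethoxyacetophenone
Product: 2 5,6,7-trimethoxy-4-oxo-4H-chromene-3-carbaldehyde
Conditions: POCl3 (3 equiv), DMF, 0 °C to 50 °C; then ice-water
Reagents that add atoms: N,N-dimethylformamide, CN(C)C=O; water, O
Why: Vilsmeier–Haack reaction of an ortho-hydroxyacetophenone, in which the acetyl methyl group is iminoformylated twice, the phenol closes ring C onto one iminium carbon with loss of dimethylamine, and aqueous work-up hydrolyses the other iminium to the 3-formyl group, a standard entry to 3-formylchromones that leaves aryl methyl ethers intact.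

Step 2
Reactants: 3 dimethyl (1-diazo-2-oxopropyl)phosphonate
Product: 4 dimethyl (1-methoxy-2-oxopropyl)phosphonate
Conditions: MeOH (3 equiv), Rh2(OAc)4 (1 mol%), PhMe, 80 °C
Reagents that add atoms: methanol, CO
Why: Rhodium-carbenoid O–H insertion, in which Rh2(OAc)4 turns the diazo carbon into an electrophilic carbenoid that methanol captures, a known route from diazophosphonates to α-alkoxy phosphonates; the new sp3 centre forms racemic and is consumed in step 3.

Step 3
Reactants: 2 5,6,7-trimethoxy-4-oxo-4H-chromene-3-carbaldehyde, 4 dimethyl (1-methoxy-2-oxopropyl)phosphonate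
Product: 5 5,6,7-trimethoxy-3-[(1Z)-2-methoxy-3-oxobut-1-en-1-yl]-4H-chromen-4-one
Conditions: 4, NaH (1.0 equiv), THF, 0 °C; then 2, −40 °C to rt; then I2 (2 mol%), CH2Cl2, daylight, rt
Reagents that add atoms: none
Why: Horner–Wadsworth–Emmons olefination, in which the preformed sodium phosphonate should add to the aldehyde carbonyl rather than to C2 of the pyranone and give the trisubstituted enol ether alkene mainly with the chromonyl group trans to the acetyl group (Z), the iodine treatment equilibrating the double bond to this thermodynamically preferred geometry.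

Step 4
Reactants: 5 5,6,7-trimethoxy-3-[(1Z)-2-methoxy-3-oxobut-1-en-1-yl]-4H-chromen-4-one
Product: 6 3-[(1Z)-3-(tert-butyldimethylsilyloxy)-2-methoxybuta-1,3-dien-1-yl]-5,6,7-trimethoxy-4H-chromen-4-one
Conditions: TBSOTf (1.1 equiv), Et3N (1.5 equiv), CH2Cl2, −78 °C to 0 °C; filtration through Et3N-deactivated silica
Reagents that add atoms: tert-butyldimethylsilyl trifluoromethanesulfonate, CC(C)(C)[Si](C)(C)OS(=O)(=O)C(F)(F)F
Why: Soft enolisation of a methyl ketone with a silyl triflate and a tertiary amine, the standard preparation of 2-silyloxy-1,3-dienes from enones, in which the methyl group is the only enolisable position, the C1=C2 geometry is untouched and the low temperature should keep the pyranone carbonyl from being silylated.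

Step 5
Reactants: 6 3-[(1Z)-3-(tert-butyldimethylsilyloxy)-2-methoxybuta-1,3-dien-1-yl]-5,6,7-trimethoxy-4H-chromen-4-one, 7 (E)-1,2-bis(phenylsulfonyl)ethene
Product: 9 3-[3-(tert-butyldimethylsilyloxy)-2-methoxyphenyl]-5,6,7-trimethoxy-4H-chromen-4-one, via trans-bis(phenylsulfonyl)cyclohexene cycloadduct 8 (not isolated)
Conditions: 7 (1.2 equiv), PhMe, 90 °C; then DBU (3 equiv), rt to 60 °C
Reagents that add atoms: none
Why: The 2-methoxy-3-silyloxydiene should add to the doubly sulfonyl-activated alkene in a concerted, normal-electron-demand [4+2] cycloaddition that forms C1'–C6' and C4'–C5' together and thereby closes ring B as a six-membered carbocycle by intermolecular cycloaddition. DBU then expels both sulfinates by E1cB-type eliminations (the second after a prototropic shift), driven by aromatisation, so no oxidant is needed; the three sp3 centres of 8 disappear and no stereocentre has to be controlled. The closest known reaction type is the Diels–Alder reaction of 2-silyloxydienes with 1,2-bis(arylsulfonyl)ethenes as acetylene equivalents, followed by base-induced loss of sulfinic acid to give arenes. The step needs chemoselectivity for the oxygenated diene over the diene made up of the chromone C2=C3 bond and the exocyclic alkene: the two oxygen donors raise its HOMO well above that of the vinylogous-ester diene, and the Z geometry places the chromonyl group outside, so the s-cis conformer is accessible. Regiochemistry is not at issue because the dienophile is symmetric; the silyl enol ether carbon becomes C3' and the methyl enol ether carbon C2', which fixes the OH/OMe pattern.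

Step 6
Reactants: 9 3-[3-(tert-butyldimethylsilyloxy)-2-methoxyphenyl]-5,6,7-trimethoxy-4H-chromen-4-one
Product: 10 3-(3-hydroxy-2-methoxyphenyl)-5,6,7-trimethoxy-4H-chromen-4-one
Conditions: TBAF (1.1 equiv), AcOH (1.1 equiv), THF, 0 °C
Reagents that add atoms: none
Why: Fluoride-mediated cleavage of an aryl silyl ether, driven by Si–F bond formation, with acetic acid buffering the phenoxide so that the base-sensitive pyranone ring and the four methyl ethers should remain untouched.

**Compound list**

1 | 2'-hydroxy-4',5',6'-trimethoxyacetophenone [1-(6-hydroxy-2,3,4-trimethoxyphenyl)ethan-1-one] | CC(=O)c1c(O)cc(OC)c(OC)c1OC | starting material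
2 | 5,6,7-trimethoxy-4-oxo-4H-chromene-3-carbaldehyde | COc1cc2occ(C=O)c(=O)c2c(OC)c1OC | intermediate
3 | dimethyl (1-diazo-2-oxopropyl)phosphonate | CC(=O)C(=[N+]=[N-])P(=O)(OC)OC | starting material
4 | dimethyl (1-methoxy-2-oxopropyl)phosphonate (racemic) | CC(=O)C(OC)P(=O)(OC)OC | intermediate
5 | 5,6,7-trimethoxy-3-[(1Z)-2-methoxy-3-oxobut-1-en-1-yl]-4H-chromen-4-one | COc1cc2occ(/C=C(OC)/C(C)=O)c(=O)c2c(OC)c1OC | intermediate
6 | 3-[(1Z)-3-(tert-butyldimethylsilyloxy)-2-methoxybuta-1,3-dien-1-yl]-5,6,7-trimethoxy-4H-chromen-4-one | COc1cc2occ(/C=C(OC)/C(=C)O[Si](C)(C)C(C)(C)C)c(=O)c2c(OC)c1OC | intermediate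
7 | (E)-1,2-bis(phenylsulfonyl)ethene | O=S(=O)(/C=C/S(=O)(=O)c1ccccc1)c1ccccc1 | starting material
8 | 3-[3-(tert-butyldimethylsilyloxy)-2-methoxy-trans-5,6-bis(phenylsulfonyl)cyclohex-2-en-1-yl]-5,6,7-trimethoxy-4H-chromen-4-one (not isolated; racemic, either configuration at C1 of the cyclohexene) | COc1cc2occ(C3C(OC)=C(O[Si](C)(C)C(C)(C)C)C[C@@H](S(=O)(=O)c4ccccc4)[C@@H]3S(=O)(=O)c3ccccc3)c(=O)c2c(OC)c1OC | intermediate
9 | 3-[3-(tert-butyldimethylsilyloxy)-2-methoxyphenyl]-5,6,7-trimethoxy-4H-chromen-4-one | COc1cc2occ(-c3cccc(O[Si](C)(C)C(C)(C)C)c3OC)c(=O)c2c(OC)c1OC | intermediate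
10 | 3-(3-hydroxy-2-methoxyphenyl)-5,6,7-trimethoxy-4H-chromen-4-one (3'-hydroxy-5,6,7,2'-tetramethoxyisoflavone) | COc1cc2occ(-c3cccc(O)c3OC)c(=O)c2c(OC)c1OC | target

**Step count**

Total: 6 steps. Longest linear sequence: 5 steps (steps 1, 3, 4, 5, 6); step 2 is a one-step side branch.

**Steps most likely to fail, with fallbacks**

Step 5. The cycloaddition may be slowed by the electron-withdrawing chromonyl group on the diene terminus, giving time for hydrolytic loss of the silyl enol ether or for reaction through the chromone C2=C3/alkene diene. The elimination may also stall after the first sulfinate has left. The fallback gives up the cycloaddition for a cross-coupling; it sets out from 1 and returns at 9. Compound 1 would be condensed with DMF dimethyl acetal (neat, 90 °C) to (E)-3-(dimethylamino)-1-(6-hydroxy-2,3,4-trimethoxyphenyl)prop-2-en-1-one F1, and iodine in methanol would cyclise this to 3-iodo-5,6,7-trimethoxy-4H-chromen-4-one F2. Commercial 3-bromo-2-methoxyphenol would be silylated (TBSCl, imidazole, DMF) to (3-bromo-2-methoxyphenoxy)(tert-butyl)dimethylsilane F3 and borylated (bis(pinacolato)diboron, PdCl2(dppf), KOAc, dioxane, 80 °C) to tert-butyl[2-methoxy-3-(4,4,5,5-tetramethyl-1,3,2-dioxaborolan-2-yl)phenoxy]dimethylsilane F4. Suzuki–Miyaura coupling of F2 with F4 (Pd(PPh3)4, K2CO3, DME/H2O, 80 °C) should give 9; premature silyl loss there would merely deliver 10.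

Step 4. The silyl triflate may silylate the pyranone carbonyl to a benzopyrylium species, which the newly formed silyl enol ether could attack at C2; the diene may also be hydrolysed during isolation. The fallback replaces the silyl dienol ether by an enol acetate made under acidic conditions; it sets out from 5 and returns at 10. Heating 5 with isopropenyl acetate and catalytic TsOH should give (3Z)-3-methoxy-4-(5,6,7-trimethoxy-4-oxo-4H-chromen-3-yl)buta-1,3-dien-2-yl acetate F5. Cycloaddition with 7 (PhMe, 110 °C) would lead to 2-methoxy-trans-4,5-bis(phenylsulfonyl)-3-(5,6,7-trimethoxy-4-oxo-4H-chromen-3-yl)cyclohex-1-en-1-yl acetate F6, and DBU would aromatise it to 2-methoxy-3-(5,6,7-trimethoxy-4-oxo-4H-chromen-3-yl)phenyl acetate F7. Brief methanolysis (K2CO3, MeOH, 0 °C) would then give 10. The acetoxy diene is less reactive than 6, so this is a second choice.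

Step 3. The phosphonate anion may attack C2 of the 3-formylchromone and open ring C, and equilibration of the alkene geometry may remain incomplete. The fallback avoids carbanions altogether; it sets out from 2 and returns at 5. Compound 2 would be condensed directly with methoxyacetone under acid (HCl-saturated AcOH, rt). Under these conditions the chromone is stable, the ketone should enolise towards its oxygen-bearing carbon, and dehydration under equilibrating conditions should give the Z enone 5. No new isolated compound arises (entry F0 below).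

**Further compounds**

F1 | step 5 | (E)-3-(dimethylamino)-1-(6-hydroxy-2,3,4-trimethoxyphenyl)prop-2-en-1-one | CN(C)/C=C/C(=O)c1c(O)cc(OC)c(OC)c1OC
F2 | step 5 | 3-iodo-5,6,7-trimethoxy-4H-chromen-4-one | COc1cc2occ(I)c(=O)c2c(OC)c1OC
F3 | step 5 | (3-bromo-2-methoxyphenoxy)(tert-butyl)dimethylsilane | COc1c(Br)cccc1O[Si](C)(C)C(C)(C)C
F4 | step 5 | tert-butyl[2-methoxy-3-(4,4,5,5-tetramethyl-1,3,2-dioxaborolan-2-yl)phenoxy]dimethylsilane | COc1c(B2OC(C)(C)C(C)(C)O2)cccc1O[Si](C)(C)C(C)(C)C
F5 | step 4 | (3Z)-3-methoxy-4-(5,6,7-trimethoxy-4-oxo-4H-chromen-3-yl)buta-1,3-dien-2-yl acetate | COc1cc2occ(/C=C(OC)/C(=C)OC(C)=O)c(=O)c2c(OC)c1OC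
F6 | step 4 | 2-methoxy-trans-4,5-bis(phenylsulfonyl)-3-(5,6,7-trimethoxy-4-oxo-4H-chromen-3-yl)cyclohex-1-en-1-yl acetate | COc1cc2occ(C3C(OC)=C(OC(C)=O)C[C@@H](S(=O)(=O)c4ccccc4)[C@@H]3S(=O)(=O)c3ccccc3)c(=O)c2c(OC)c1OC
F7 | step 4 | 2-methoxy-3-(5,6,7-trimethoxy-4-oxo-4H-chromen-3-yl)phenyl acetate | COc1cc2occ(-c3cccc(OC(C)=O)c3OC)c(=O)c2c(OC)c1OC
F0 | step 3 | none | none
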